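**Retrosynthetic overview**
1. The p-quinone is released last from a 4-silyloxy-2,5-dimethoxyphenol (fluoride, then DDQ); the same fluoride frees the second indole N–H.
2. Key disconnection: both C(OMe)–C(=O) bonds of the six-membered ring. This gives two three-carbon halves of equal size, a β-lithio-β-methoxyacrylate ester carrying the 2,7-diprenylated indole and a β-methoxyacryloylsilane carrying the N-silylindole. Vinyllithium addition, Brook rearrangement and ring closure on the ester join them in one operation as a [3+3] benzannulation.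
3. Enabling feature: the quinone ring is a head-to-tail pair of identical C(=O)–C(indol-3-yl)=C(OMe) units, so each new bond links a methoxy-bearing sp2 carbon to a carbonyl carbon. The methoxy carbon beside the hindered indole can be lithiated cis to its own ester carbon. The carbonyl carbon beside the other indole, brought in as an acylsilane, passes the charge through its C(indolyl)=C(OMe) vinyl group to the second methoxy carbon.
4. Both halves come from indole-3-acetic esters by Claisen formylation and O-methylation. The hindered one comes from a Fischer indolization, C2 reverse prenylation through the 3-chloroindolenine and C7 Stille prenylation; the acylsilane comes from methyl indole-3-acetate through its morpholine amide and PhMe2SiLi.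
5. Ring order: pyrrole ring of the substituted indole (step 1), then the central carbocycle (step 11), oxidized to the quinone in step 12.

Key step: step 11

Remark: the target has no stereocentre; hindered rotation about the bond between the 2-tert-alkylindole and the quinone is not specified in the target and is left uncontrolled. The two reagent preparations (prenylborane, silyllithium) are counted as steps.

**Step 1**
Reactants: 1 (2-bromophenyl)hydrazine hydrochloride; 2 methyl 4,4-dimethoxybutanoate
Product: 3 methyl 2-(7-bromo-1H-indol-3-yl)acetate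
Conditions: H2SO4 (cat.), MeOH, reflux
Reagents that add atoms: none
Why: Fischer indole synthesis, in which the hydrazone of the unmasked aldehyde can form its ene-hydrazine only toward the CH2 group (so C3 carries CH2CO2Me) and the sigmatropic shift can use only the free ortho position (so bromine ends at C7).

**Step 2**
Reactants: 4 9-borabicyclo[3.3.1]nonane (9-BBN); 5 3-methylbuta-1,2-diene
Product: 6 9-(3-methylbut-2-en-1-yl)-9-borabicyclo[3.3.1]nonane (B-prenyl-9-BBN, used as THF solution)
Conditions: THF, 0 °C to rt
Reagents that add atoms: none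
Why: Allene hydroboration, in which the bulky borane places boron on the unsubstituted terminal carbon and hydrogen on the central carbon, which should give the prenylborane directly.

**Step 3**
Reactants: 3 methyl 2-(7-bromo-1H-indol-3-yl)acetate; 6 B-prenyl-9-BBN
Product: 8 methyl 2-[7-bromo-2-(2-methylbut-3-en-2-yl)-1H-indol-3-yl]acetate, via 3-chloroindolenine 7 (not isolated)
Conditions: t-BuOCl, Et3N, THF, −78 °C; then 6 (THF solution), −78 °C to rt
Reagents that add atoms: none
Why: C3 chlorination gives the 3-chloroindolenine, whose C=N is allylborated by 6 through a six-membered SE2′ transition state that delivers the tertiary allyl terminus to C2, and loss of HCl restores the indole (the known C2 reverse prenylation of 3-substituted indoles).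

**Step 4**
Reactants: 8 methyl 2-[7-bromo-2-(2-methylbut-3-en-2-yl)-1H-indol-3-yl]acetate; 9 tributyl(3-methylbut-2-en-1-yl)stannane
Product: 10 methyl 2-[2-(2-methylbut-3-en-2-yl)-7-(3-methylbut-2-en-1-yl)-1H-indol-3-yl]acetate
Conditions: Pd(PPh3)4 (5 mol%), DMF, 100 °C
Reagents that add atoms: none
Why: Stille coupling of the aryl bromide, in which the allyl group should be transferred mainly through its unsubstituted terminus to give the linear prenyl arene, while the free N–H, the ester and the hindered terminal vinyl group are tolerated.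

**Step 5**
Reactants: 10 methyl 2-[2-(2-methylbut-3-en-2-yl)-7-(3-methylbut-2-en-1-yl)-1H-indol-3-yl]acetate
Product: 12 methyl (E)-3-methoxy-2-[2-(2-methylbut-3-en-2-yl)-7-(3-methylbut-2-en-1-yl)-1H-indol-3-yl]prop-2-enoate, via hydroxymethylene ester 11 (not isolated)
Conditions: NaH, HCO2Me, THF, 0 °C to rt; aq. HCl work-up; then Me2SO4, K2CO3, acetone, rt
Reagents that add atoms: methyl formate (COC=O); dimethyl sulfate (COS(=O)(=O)OC)
Why: Crossed Claisen formylation of the arylacetate enolate followed by O-methylation of the enol is the standard route to β-methoxyacrylates, the E isomer (methoxy trans to ester) being the thermodynamically favoured one and K2CO3 being too weak to ionize the hindered indole N–H.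

**Step 6**
Reactants: 13 methyl 2-(1H-indol-3-yl)acetate
Product: 15 methyl (E)-2-(1H-indol-3-yl)-3-methoxyprop-2-enoate, via hydroxymethylene ester 14 (not isolated)
Conditions: NaH, HCO2Me, THF, 0 °C to rt; aq. HCl work-up; then Me2SO4, K2CO3, acetone, rt
Reagents that add atoms: methyl formate (COC=O); dimethyl sulfate (COS(=O)(=O)OC)
Why: The same Claisen formylation and enol O-methylation as in step 5, in which only the acidic enol is ionized by K2CO3 so that a limited amount of dimethyl sulfate should methylate oxygen and leave the indole N–H free.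

**Step 7**
Reactants: 15 methyl (E)-2-(1H-indol-3-yl)-3-methoxyprop-2-enoate
Product: 16 methyl (E)-3-methoxy-2-[1-(triisopropylsilyl)-1H-indol-3-yl]prop-2-enoate
Conditions: NaH, THF, 0 °C; then TIPSCl, 0 °C to rt
Reagents that add atoms: triisopropylsilyl chloride (CC(C)[Si](Cl)(C(C)C)C(C)C)
Why: N-Silylation, in which the indole N–H is the only acidic site of 15 and the bulky silyl group later shields C2–H from bases and is removed by fluoride.

**Step 8**
Reactants: 16 methyl (E)-3-methoxy-2-[1-(triisopropylsilyl)-1H-indol-3-yl]prop-2-enoate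
Product: 17 (E)-3-methoxy-1-(morpholin-4-yl)-2-[1-(triisopropylsilyl)-1H-indol-3-yl]prop-2-en-1-one
Conditions: morpholine, i-PrMgCl, THF, −10 °C to rt; aq. NH4Cl
Reagents that add atoms: morpholine (C1COCCN1)
Why: Bodroux reaction, in which the hard chloromagnesium amide of morpholine should attack the ester carbonyl and not the methoxy-bearing β-carbon, giving the amide needed for clean mono-addition of a silyl anion.

**Step 9**
Reactants: 18 chlorodimethylphenylsilane
Product: 19 dimethylphenylsilyllithium (THF solution)
Conditions: Li, THF, 0 °C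
Reagents that add atoms: lithium ([Li])
Why: Reductive metalation of the chlorosilane by lithium through the disilane is the standard preparation of this silyllithium.

**Step 10**
Reactants: 17 (E)-3-methoxy-1-(morpholin-4-yl)-2-[1-(triisopropylsilyl)-1H-indol-3-yl]prop-2-en-1-one; 19 dimethylphenylsilyllithium
Product: 20 (E)-1-[dimethyl(phenyl)silyl]-3-methoxy-2-[1-(triisopropylsilyl)-1H-indol-3-yl]prop-2-en-1-one
Conditions: THF, −78 °C; aq. NH4Cl
Reagents that add atoms: none
Why: Acylsilane synthesis from a morpholine amide, in which the silyllithium adds to the amide carbonyl to give a tetrahedral lithium alkoxide that collapses only on work-up (no over-addition), 1,2-attack being favoured because the β-carbon is donor-substituted and hindered.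

**Step 11**
Reactants: 12 methyl (E)-3-methoxy-2-[2-(2-methylbut-3-en-2-yl)-7-(3-methylbut-2-en-1-yl)-1H-indol-3-yl]prop-2-enoate; 20 (E)-1-[dimethyl(phenyl)silyl]-3-methoxy-2-[1-(triisopropylsilyl)-1H-indol-3-yl]prop-2-en-1-one
Product: 25 4-{[dimethyl(phenyl)silyl]oxy}-2,5-dimethoxy-6-[2-(2-methylbut-3-en-2-yl)-7-(3-methylbut-2-en-1-yl)-1H-indol-3-yl]-3-[1-(triisopropylsilyl)-1H-indol-3-yl]phenol, via dilithio acrylate 21 (not isolated), via silyl alkoxide 22 (not isolated), via siloxy trienolate 23 (not isolated), via cyclohexadienone 24 (not isolated)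
Conditions: LDA (LiN(i-Pr)2, 2.2 equiv), THF, −78 °C; then 20, −78 °C to rt; aq. NH4Cl
Reagents that add atoms: none
Why: Proposed new method: LDA removes the indole N–H and then the vinyl hydrogen of 12 that lies cis to the ester (carbonyl-chelated vinylic lithiation), and the vinyllithium 21 adds to the aldehyde-like acylsilane carbonyl of 20 to give the α-silyl alkoxide 22, which forms the first C(OMe)–C(O) bond. A [1,2]-Brook rearrangement then moves silicon from carbon to oxygen and leaves a carbanion delocalized through both flanking vinyl groups into the ester (siloxy trienolate 23); its far methoxy-bearing terminus closes on the ester carbon, methoxide leaves to give dienone 24, and tautomerization to the phenoxide makes the sequence irreversible. The closest known reaction types are the Brook-rearrangement-mediated [3+2] and [3+4] annulations of β-substituted acryloylsilanes with ketone enolates and the siloxyallyl anions formed from vinyllithiums and acylsilanes; new here is a β-lithioacrylate as partner, whose own ester traps the relayed anion so that a benzene ring results. The single ring formed is the central carbocycle, closed by attack of the terminal carbanion on the ester carbonyl in a six-membered closure (6-exo-trig at the carbonyl, equally a 6π-electrocyclization of the 1-oxidotriene as in dienylketene benzannulations). No stereocentre remains, since the carbinol carbon of 22 and the sp3 carbon of 24 both become aromatic carbons. The step needs cross- over self-condensation, 1,2- over 1,4-addition, silyl migration before lactonization and closure at the far terminus: the acylsilane is far more electrophilic than the vinylogous carbonate ester of 21 at −78 °C, its β-carbon is deactivated by the methoxy donor, the doubly allylic ester-conjugated carbanion drives a fast shift of the small PhMe2Si group, and only the far terminus can reach the ester in a six-membered ring, the cis relation of lithium and ester in 21 fixing the geometry on that side.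

**Step 12**
Reactants: 25 4-{[dimethyl(phenyl)silyl]oxy}-2,5-dimethoxy-6-[2-(2-methylbut-3-en-2-yl)-7-(3-methylbut-2-en-1-yl)-1H-indol-3-yl]-3-[1-(triisopropylsilyl)-1H-indol-3-yl]phenol
Product: 27 2,5-dimethoxy-3-(1H-indol-3-yl)-6-[2-(2-methylbut-3-en-2-yl)-7-(3-methylbut-2-en-1-yl)-1H-indol-3-yl]cyclohexa-2,5-diene-1,4-dione, via hydroquinone 26 (not isolated)
Conditions: TBAF, AcOH, THF, 0 °C to rt; then DDQ, 0 °C
Reagents that add atoms: none
Why: Buffered fluoride desilylation cleaves the aryl O–Si and indole N–Si bonds and the electron-rich 2,5-dimethoxyhydroquinone 26 should be oxidized by DDQ faster than either indole (hydroquinone-to-quinone oxidation); any 26 already formed in step 11 by loss of the labile O-silyl group converges here.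

**Compound list**
1 | (2-bromophenyl)hydrazine hydrochloride | Cl.NNc1ccccc1Br | starting material
2 | methyl 4,4-dimethoxybutanoate | COC(=O)CCC(OC)OC | starting material
3 | methyl 2-(7-bromo-1H-indol-3-yl)acetate | COC(=O)Cc1c[nH]c2c(Br)cccc12 | intermediate
4 | 9-borabicyclo[3.3.1]nonane (9-BBN) | B1C2CCCC1CCC2 | starting material
5 | 3-methylbuta-1,2-diene | CC(C)=C=C | starting material
6 | 9-(3-methylbut-2-en-1-yl)-9-borabicyclo[3.3.1]nonane | CC(C)=CCB1C2CCCC1CCC2 | intermediate
7 | methyl 2-(7-bromo-3-chloro-3H-indol-3-yl)acetate (racemic) | COC(=O)CC1(Cl)C=Nc2c(Br)cccc21 | intermediate (not isolated)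
8 | methyl 2-[7-bromo-2-(2-methylbut-3-en-2-yl)-1H-indol-3-yl]acetate | COC(=O)Cc1c(C(C)(C)C=C)[nH]c2c(Br)cccc12 | intermediate
9 | tributyl(3-methylbut-2-en-1-yl)stannane | CCCC[Sn](CCCC)(CCCC)CC=C(C)C | starting material
10 | methyl 2-[2-(2-methylbut-3-en-2-yl)-7-(3-methylbut-2-en-1-yl)-1H-indol-3-yl]acetate | COC(=O)Cc1c(C(C)(C)C=C)[nH]c2c(CC=C(C)C)cccc12 | intermediate
11 | methyl 3-hydroxy-2-[2-(2-methylbut-3-en-2-yl)-7-(3-methylbut-2-en-1-yl)-1H-indol-3-yl]prop-2-enoate (enol of the α-formyl ester) | COC(=O)C(=CO)c1c(C(C)(C)C=C)[nH]c2c(CC=C(C)C)cccc12 | intermediate (not isolated)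
12 | methyl (E)-3-methoxy-2-[2-(2-methylbut-3-en-2-yl)-7-(3-methylbut-2-en-1-yl)-1H-indol-3-yl]prop-2-enoate | CO/C=C(/C(=O)OC)c1c(C(C)(C)C=C)[nH]c2c(CC=C(C)C)cccc12 | intermediate
13 | methyl 2-(1H-indol-3-yl)acetate | COC(=O)Cc1c[nH]c2ccccc12 | starting material
14 | methyl 3-hydroxy-2-(1H-indol-3-yl)prop-2-enoate (enol of the α-formyl ester) | COC(=O)C(=CO)c1c[nH]c2ccccc12 | intermediate (not isolated)
15 | methyl (E)-2-(1H-indol-3-yl)-3-methoxyprop-2-enoate | CO/C=C(/C(=O)OC)c1c[nH]c2ccccc12 | intermediate
16 | methyl (E)-3-methoxy-2-[1-(triisopropylsilyl)-1H-indol-3-yl]prop-2-enoate | CO/C=C(/C(=O)OC)c1cn([Si](C(C)C)(C(C)C)C(C)C)c2ccccc12 | intermediate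
17 | (E)-3-methoxy-1-(morpholin-4-yl)-2-[1-(triisopropylsilyl)-1H-indol-3-yl]prop-2-en-1-one | CO/C=C(/C(=O)N1CCOCC1)c1cn([Si](C(C)C)(C(C)C)C(C)C)c2ccccc12 | intermediate
18 | chlorodimethylphenylsilane | C[Si](C)(Cl)c1ccccc1 | starting material
19 | dimethylphenylsilyllithium | [Li][Si](C)(C)c1ccccc1 | intermediate
20 | (E)-1-[dimethyl(phenyl)silyl]-3-methoxy-2-[1-(triisopropylsilyl)-1H-indol-3-yl]prop-2-en-1-one | CO/C=C(/C(=O)[Si](C)(C)c1ccccc1)c1cn([Si](C(C)C)(C(C)C)C(C)C)c2ccccc12 | intermediate
21 | N,C-dilithio derivative of 12 (lithium on N1 and on the methoxy-bearing vinyl carbon, cis to the ester) | CO/C([Li])=C(/C(=O)OC)c1c(C(C)(C)C=C)n([Li])c2c(CC=C(C)C)cccc12 | intermediate (not isolated)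
22 | lithium α-silyl alkoxide from addition of 21 to 20 (racemic at the carbinol carbon) | COC(=O)/C(c1c(C(C)(C)C=C)n([Li])c2c(CC=C(C)C)cccc12)=C(OC)\C(O[Li])([Si](C)(C)c1ccccc1)/C(=C/OC)c1cn([Si](C(C)C)(C(C)C)C(C)C)c2ccccc12 | intermediate (not isolated)
23 | lithium siloxy trienolate formed by the Brook shift (delocalized, geometry labile) | COC(O[Li])=C(c1c(C(C)(C)C=C)n([Li])c2c(CC=C(C)C)cccc12)C(OC)=C(O[Si](C)(C)c1ccccc1)C(=COC)c1cn([Si](C(C)C)(C(C)C)C(C)C)c2ccccc12 | intermediate (not isolated)
24 | 4-silyloxy-3,6-dimethoxy-cyclohexa-2,4-dien-1-one formed by ring closure (N-lithio, racemic at C6) | COC1C(=O)C(c2c(C(C)(C)C=C)n([Li])c3c(CC=C(C)C)cccc23)=C(OC)C(O[Si](C)(C)c2ccccc2)=C1c1cn([Si](C(C)C)(C(C)C)C(C)C)c2ccccc12 | intermediate (not isolated)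
25 | 4-{[dimethyl(phenyl)silyl]oxy}-2,5-dimethoxy-6-[2-(2-methylbut-3-en-2-yl)-7-(3-methylbut-2-en-1-yl)-1H-indol-3-yl]-3-[1-(triisopropylsilyl)-1H-indol-3-yl]phenol | COc1c(O)c(c2c(C(C)(C)C=C)[nH]c3c(CC=C(C)C)cccc23)c(OC)c(O[Si](C)(C)c2ccccc2)c1c1cn([Si](C(C)C)(C(C)C)C(C)C)c2ccccc12 | intermediate
26 | 2,5-dimethoxy-3-(1H-indol-3-yl)-6-[2-(2-methylbut-3-en-2-yl)-7-(3-methylbut-2-en-1-yl)-1H-indol-3-yl]benzene-1,4-diol | COc1c(O)c(c2c(C(C)(C)C=C)[nH]c3c(CC=C(C)C)cccc23)c(OC)c(O)c1c1c[nH]c2ccccc12 | intermediate (not isolated)
27 | 2,5-dimethoxy-3-(1H-indol-3-yl)-6-[2-(2-methylbut-3-en-2-yl)-7-(3-methylbut-2-en-1-yl)-1H-indol-3-yl]cyclohexa-2,5-diene-1,4-dione (CNP0163342.0) | C=CC(C)(C)c1[nH]c2c(CC=C(C)C)cccc2c1C1=C(OC)C(=O)C(c2c[nH]c3ccccc23)=C(OC)C1=O | target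

**Totals and risks**
Total step count: 12 (ten on the substrates plus two reagent preparations). Longest linear sequence: 6 steps (steps 1, 3, 4, 5, 11, 12).

Steps most likely to fail:

Step 11 (Proposed new method). The relay may stall in three ways: the alkoxide may lactonize onto the ester before silicon migrates, the delocalized anion may be protonated instead of closing, or the lithioacrylate may condense with itself. The fallback sets out from 12 and 17 and comes back to the route at 27. The dilithio species 21 (LDA, THF, −78 °C) is acylated at −78 °C by the morpholine amide 17, whose tetrahedral adduct releases the ketone only on work-up, which should give the divinyl ketone methyl (2E,5E)-3,6-dimethoxy-2-[2-(2-methylbut-3-en-2-yl)-7-(3-methylbut-2-en-1-yl)-1H-indol-3-yl]-4-oxo-5-[1-(triisopropylsilyl)-1H-indol-3-yl]hexa-2,5-dienoate F1. Lithium 2,2,6,6-tetramethylpiperidide (LiTMP, 2.2 equiv, THF, −78 °C to 0 °C) then removes the N–H and the vinyl hydrogen at C6 that lies cis to the ketone, and the new vinyllithium closes on the ester carbonyl with loss of methoxide to give the N-silyl quinone 2,5-dimethoxy-3-[2-(2-methylbut-3-en-2-yl)-7-(3-methylbut-2-en-1-yl)-1H-indol-3-yl]-6-[1-(triisopropylsilyl)-1H-indol-3-yl]cyclohexa-2,5-diene-1,4-dione F2. TBAF/AcOH in THF removes the silyl group and gives 27. Both C–C bond formations are organolithium acylations by an amide or an ester and the metalation is the carbonyl-directed vinylic lithiation already used for 12, so only known reaction types are involved; the ring is built in two operations and the hydroquinone stage is bypassed.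

Step 10. The silyl anion may add in conjugate fashion to the methoxy-bearing carbon (addition–elimination), or the acylsilane may be cleaved by base during work-up. The fallback sets out from 16 and comes back at 20 by building the acylsilane through the alcohol oxidation level. Reduction of 16 with i-Bu2AlH (CH2Cl2, −78 °C) should give (E)-3-methoxy-2-[1-(triisopropylsilyl)-1H-indol-3-yl]prop-2-en-1-ol F3. Oxidation with MnO2 (CH2Cl2, rt) gives (E)-3-methoxy-2-[1-(triisopropylsilyl)-1H-indol-3-yl]prop-2-enal F4. Addition of 19 (THF, −78 °C, AcOH quench at −78 °C to forestall the Brook shift) gives (E)-1-[dimethyl(phenyl)silyl]-3-methoxy-2-[1-(triisopropylsilyl)-1H-indol-3-yl]prop-2-en-1-ol F5. Swern oxidation ((COCl)2, DMSO, Et3N, −78 °C) of this α-silyl carbinol gives 20.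

Step 4. Regiocontrol in the allyl transfer may be lost, with coupling through the substituted terminus giving the 1,1-dimethylallyl isomer. The fallback sets out from 8 and comes back at 10 by separating C–C coupling from installation of the trisubstituted alkene. Stille coupling of 8 with allyltributylstannane (Pd(PPh3)4, DMF, 100 °C), which has no regiochemical ambiguity, should give methyl 2-[2-(2-methylbut-3-en-2-yl)-7-(prop-2-en-1-yl)-1H-indol-3-yl]acetate F6. Cross-metathesis with excess 2-methylbut-2-ene (second-generation Grubbs catalyst, RuCl2(H2IMes)(PCy3)(=CHPh), CH2Cl2, 40 °C) then converts the allyl group into the prenyl group of 10; the vinyl group on the quaternary carbon at C2 is too hindered to take part.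

**Further compounds**
F1 | step 11 | methyl (2E,5E)-3,6-dimethoxy-2-[2-(2-methylbut-3-en-2-yl)-7-(3-methylbut-2-en-1-yl)-1H-indol-3-yl]-4-oxo-5-[1-(triisopropylsilyl)-1H-indol-3-yl]hexa-2,5-dienoate | COC(=O)/C(c1c(C(C)(C)C=C)[nH]c2c(CC=C(C)C)cccc12)=C(OC)\C(=O)/C(=C/OC)c1cn([Si](C(C)C)(C(C)C)C(C)C)c2ccccc12
F2 | step 11 | 2,5-dimethoxy-3-[2-(2-methylbut-3-en-2-yl)-7-(3-methylbut-2-en-1-yl)-1H-indol-3-yl]-6-[1-(triisopropylsilyl)-1H-indol-3-yl]cyclohexa-2,5-diene-1,4-dione | C=CC(C)(C)c1[nH]c2c(CC=C(C)C)cccc2c1C1=C(OC)C(=O)C(c2cn([Si](C(C)C)(C(C)C)C(C)C)c3ccccc23)=C(OC)C1=O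
F3 | step 10 | (E)-3-methoxy-2-[1-(triisopropylsilyl)-1H-indol-3-yl]prop-2-en-1-ol | CO/C=C(/CO)c1cn([Si](C(C)C)(C(C)C)C(C)C)c2ccccc12
F4 | step 10 | (E)-3-methoxy-2-[1-(triisopropylsilyl)-1H-indol-3-yl]prop-2-enal | CO/C=C(/C=O)c1cn([Si](C(C)C)(C(C)C)C(C)C)c2ccccc12
F5 | step 10 | (E)-1-[dimethyl(phenyl)silyl]-3-methoxy-2-[1-(triisopropylsilyl)-1H-indol-3-yl]prop-2-en-1-ol (racemic) | CO/C=C(/C(O)[Si](C)(C)c1ccccc1)c1cn([Si](C(C)C)(C(C)C)C(C)C)c2ccccc12
F6 | step 4 | methyl 2-[2-(2-methylbut-3-en-2-yl)-7-(prop-2-en-1-yl)-1H-indol-3-yl]acetate | COC(=O)Cc1c(C(C)(C)C=C)[nH]c2c(CC=C)cccc12
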